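Ring B is disconnected last. It is a pentasubstituted resorcinol (O on a3 and a5, H on a4, carbon on a6, a1 and a2, the last two shared with the seven-membered ring C), exactly the pattern produced when a cycloalkenyl vinylketene and a terminal ynol ether are merged. One photochemical operation on a benzo-fused (ring D) cycloheptenyl diazomethyl ketone that already holds Ca, Cf and the protected Ce carbinol makes four ring B bonds and delivers a free a3 phenol next to Ce and a silyl ether on a5. Ca comes from a rhodium-catalysed conjugate arylation, Cf from an allylboration, ring C from olefin metathesis; rings E and F follow.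

Key step: step 12

Labels: ring B = a1–a6 (a1 bonded to the ring C CH2, a2 to Cf); ring D = d1–d6 (d1 on Cf, d6 on Ca, OMe on d3 and d5); Ca = ring C CH(aryl); Cg = ring C CH2; Cf = CH shared by rings C and E; Ce = ring E OCH(aryl); C7' = ring F CH(aryl) on a6; C8' = ring F OCH(aryl) on the a5 oxygen.

Remark on Ce: ring E is closed by ionisation at Ce, so the configuration of the Ce carbinol carried through the route has no bearing on the target; the anti isomer (Ce S, Cf R) is carried because the allylboration gives it.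

Assumption: 20 is treated as a purchasable reagent, and the catalyst of step 3 is written with the sense of induction known for its closest substrates (the mirror-image catalyst would be used if this substrate reversed it).

Step 1
Reactants: 1 2-bromo-3,5-dimethoxybenzaldehyde; 2 bis(pinacolato)borylmethane
Product: 3 (E)-2-[2-(2-bromo-3,5-dimethoxyphenyl)ethenyl]-4,4,5,5-tetramethyl-1,3,2-dioxaborolane
Conditions: lithium 2,2,6,6-tetramethylpiperidide (LiTMP, 1.2 equiv), 2, THF, 0 °C; then 1, −78 °C to rt; H2O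
Reagents that add atoms: none
Why: Boron-Wittig olefination, in which the α-boryl carbanion adds to the aldehyde and B–O elimination gives the E-alkenylboronate, the amide base being consumed before 1 is added so that the aryl bromide is untouched.

Step 2
Reactants: 3 (E)-alkenylboronate
Product: 4 (E)-2-[3-(2-bromo-3,5-dimethoxyphenyl)prop-2-en-1-yl]-4,4,5,5-tetramethyl-1,3,2-dioxaborolane
Conditions: ClCH2I (2 equiv), n-BuLi (1.7 equiv, added last), THF, −78 °C to rt
Reagents that add atoms: chloroiodomethane, ClCI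
Why: Matteson homologation, in which chloromethyllithium formed in situ adds to boron and 1,2-migration of the alkenyl group with loss of chloride inserts CH2 with retention of the E geometry, iodine–lithium exchange on ClCH2I being faster than bromine–lithium exchange on the arene.

Step 3
Reactants: 4 (E)-allylboronate; 5 4-methoxybenzaldehyde
Product: 7 (1S,2R)-2-(2-bromo-3,5-dimethoxyphenyl)-1-(4-methoxyphenyl)but-3-en-1-ol (anti), via pinacol borate ester 6 (not isolated)
Conditions: (S)-3,3'-bis(2,4,6-triisopropylphenyl)-1,1'-binaphthyl-2,2'-diyl hydrogen phosphate ((S)-TRIP, 5 mol%), 4 Å MS, toluene, −30 to 0 °C; aq NaHCO3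
Reagents that add atoms: none
Why: Chiral phosphoric acid catalysed allylboration through a closed chair (Zimmerman–Traxler) transition state, in which the E-γ-aryl group sits equatorial so that the anti diastereomer forms and the catalyst selects the aldehyde face, fixing Cf (R) together with Ce (S).

Step 4
Reactants: 7 anti homoallylic alcohol
Product: 8 tert-butyldimethylsilyl ether of 7 (Ce S, Cf R)
Conditions: TBSOTf (1.3 equiv), 2,6-lutidine (2 equiv), CH2Cl2, −78 to 0 °C
Reagents that add atoms: tert-butyldimethylsilyl trifluoromethanesulfonate, CC(C)(C)[Si](C)(C)OS(=O)(=O)C(F)(F)F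
Why: Silylation of a secondary benzylic alcohol under buffered, non-acidic conditions that touch no stereocenter.

Step 5
Reactants: 8 aryl bromide
Product: 10 2-[(1S,2R)-1-(tert-butyldimethylsilyloxy)-1-(4-methoxyphenyl)but-3-en-2-yl]-4,6-dimethoxybenzaldehyde, via aryllithium 9 (not isolated)
Conditions: n-BuLi (1.05 equiv), THF, −78 °C, 10 min; DMF (3 equiv), −78 to 0 °C; H2O
Reagents that add atoms: N,N-dimethylformamide, CN(C)C=O
Why: Bromine–lithium exchange at −78 °C is faster than any deprotonation, and the aryllithium is formylated by DMF (Bouveault formylation) at d6.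

Step 6
Reactants: 10 aldehyde; 11 3,3-dimethoxybutan-2-one
Product: 12 (E)-1-{2-[(1S,2R)-1-(tert-butyldimethylsilyloxy)-1-(4-methoxyphenyl)but-3-en-2-yl]-4,6-dimethoxyphenyl}-4,4-dimethoxypent-1-en-3-one
Conditions: NaOH (2 M aq, 2 equiv), MeOH/THF, 40 °C
Reagents that add atoms: none
Why: Claisen–Schmidt aldol condensation in which the ketone can enolise only at its methyl group and the aldehyde has no α-hydrogen, so a single E-enone should result.

Step 7
Reactants: 12 enone; 13 4-methoxyphenylboronic acid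
Product: 14 (1S)-1-{2-[(1S,2R)-1-(tert-butyldimethylsilyloxy)-1-(4-methoxyphenyl)but-3-en-2-yl]-4,6-dimethoxyphenyl}-4,4-dimethoxy-1-(4-methoxyphenyl)pentan-3-one
Conditions: [Rh(cod)Cl]2 (3 mol%), (R)-BINAP (6.6 mol%), 13 (3 equiv), KOH (0.5 equiv), 1,4-dioxane/H2O 10:1, 60 °C
Reagents that add atoms: none
Why: Hayashi–Miyaura asymmetric 1,4-addition, in which the aryl–rhodium/(R)-BINAP species carbometalates the re face of the enone α-carbon (catalyst control, as for acyclic E-enones) and so sets Ca (S), water protonating the oxa-π-allyl rhodium so that no hydride able to move the Cf vinyl group is formed.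

Step 8
Reactants: 14 ketone
Product: 15 (4S)-2-(1,1-dimethoxyethyl)-4-(4-methoxyphenyl)-4-{2-[(1S,2R)-1-(tert-butyldimethylsilyloxy)-1-(4-methoxyphenyl)but-3-en-2-yl]-4,6-dimethoxyphenyl}but-1-ene
Conditions: Ph3PCH3Br (3.0 equiv), KN(SiMe3)2 (2.8 equiv), THF, 0 °C; 14, rt to 45 °C
Reagents that add atoms: methyltriphenylphosphonium bromide, C[P+](c1ccccc1)(c1ccccc1)c1ccccc1.[Br-]
Why: Wittig methylenation of an α,α-dialkoxy ketone, which is activated toward ylide addition, the base being kept below the amount of phosphonium salt so that no free strong base can isomerise the Cf vinyl group.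

Step 9
Reactants: 15 ketal
Product: 16 (5S)-5-{2-[(1S,2R)-1-(tert-butyldimethylsilyloxy)-1-(4-methoxyphenyl)but-3-en-2-yl]-4,6-dimethoxyphenyl}-5-(4-methoxyphenyl)-3-methylidenepentan-2-one
Conditions: PPTS (0.2 equiv), acetone/H2O 10:1, rt
Reagents that add atoms: water, O
Why: Mild acid hydrolysis of a dimethyl ketal through an allyl-stabilised oxocarbenium ion, pyridinium tosylate being too weak an acid to ionise the benzylic silyl ether.

Step 10
Reactants: 16 diene
Product: 17 1-[(5S,9R)-9-[(S)-(tert-butyldimethylsilyloxy)(4-methoxyphenyl)methyl]-2,4-dimethoxy-5-(4-methoxyphenyl)-6,9-dihydro-5H-benzo[7]annulen-7-yl]ethan-1-one (ring C closed, a1=a2)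
Conditions: second-generation Hoveyda–Grubbs catalyst [RuCl2(H2IMes)(=CH-C6H4-2-OiPr)] (10 mol%), 1,4-benzoquinone (20 mol%), toluene (5 mM), 80 °C
Reagents that add atoms: none
Why: Ring-closing olefin metathesis, in which the catalyst loads on the monosubstituted vinyl group and closes onto the 1,1-disubstituted enone alkene, the ortho-disposed tethers on ring D favouring the seven-membered ring and loss of ethene driving the reaction while Ca and Cf stay untouched.

Step 11
Reactants: 17 cycloheptenyl methyl ketone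
Product: 19 2-diazo-1-[(5S,9R)-9-[(S)-(tert-butyldimethylsilyloxy)(4-methoxyphenyl)methyl]-2,4-dimethoxy-5-(4-methoxyphenyl)-6,9-dihydro-5H-benzo[7]annulen-7-yl]ethan-1-one, via trifluoroacetyl diketone 18 (not isolated)
Conditions: LiN(SiMe3)2 (1.1 equiv), THF, −78 °C; CF3CO2CH2CF3 (1.2 equiv), −78 °C; cold 5% aq HCl; then MsN3 (1.5 equiv), Et3N (1.5 equiv), H2O (1 equiv), MeCN, rt
Reagents that add atoms: methanesulfonyl azide, CS(=O)(=O)N=[N+]=[N-]; 2,2,2-trifluoroethyl trifluoroacetate, O=C(OCC(F)(F)F)C(F)(F)F (its trifluoroacetyl group is carried only by 18)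
Why: Detrifluoroacetylative diazo transfer, in which kinetic deprotonation at the methyl group (not at the γ-position Cf) and Claisen trifluoroacetylation activate the ketone for diazo transfer with loss of the trifluoroacetyl group, a route that avoids acylating diazomethane with an enoyl chloride, where dipolar cycloaddition to the alkene competes.

Step 12
Reactants: 19 cycloheptenyl diazomethyl ketone; 20 triisopropylsilyloxyacetylene
Product: 25 (5S,10S)-5-[(S)-(tert-butyldimethylsilyloxy)(4-methoxyphenyl)methyl]-7,9-dimethoxy-10-(4-methoxyphenyl)-2-(triisopropylsilyloxy)-10,11-dihydro-5H-dibenzo[a,d][7]annulen-4-ol (a3 OH, a5 OTIPS, a4 and a6 H), via vinylketene 21 (not isolated), via alkenylcyclobutenone 22 (not isolated), via dienylketene 23 (not isolated), via cyclohexadienone 24 (not isolated)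
Conditions: 20 (2 equiv), ClCH2CH2Cl (0.05 M, degassed, filtered through basic Al2O3), hν 300 nm (Pyrex), rt; then 80 °C in the dark
Reagents that add atoms: none
Why: Light expels N2 from 19 and the alkenyl carbon a1 migrates to the diazo carbon (Wolff rearrangement) to give vinylketene 21, which adds the electron-rich alkyne 20 in a thermal (2+2) cycloaddition to cyclobutenone 22; on warming, 22 opens in a 4π electrocyclic step to dienylketene 23, which closes in a 6π electrocyclic step to dienone 24 and tautomerises to phenol 25. The closest known reaction type is the Danheiser benzannulation in its photochemical Wolff variant, which converts cycloalkenyl diazomethyl ketones and siloxyalkynes into resorcinol monosilyl ethers. Ring B is the only ring closed, by 6π electrocyclisation of the dienylketene (a3 to a2), after a1–a6 (migration), a3–a4 and a5–a6 (cycloaddition) have been made. No stereocenter is created, and Ca, Cf and Ce lie outside the reacting π system. The one selectivity needed is regiochemical: the nucleophilic CH terminus of the ynol ether bonds to the electrophilic ketene carbonyl carbon, so the silyloxy group ends on a5 and the free hydroxyl on a3 with a4-H between them, and the polarity of 20 secures this. The ketenyl group on a1 is cis to a2-H and trans to Cf across the ring alkene, which excludes a 1,5-hydrogen shift from Cf, and 300 nm light keeps the alkoxyarene chromophores from absorbing.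

Step 13
Reactants: 25 phenol
Product: 26 1-bromo derivative of 25 (Br on a6; Ca S, Cf S, Ce S)
Conditions: NBS (1.0 equiv), CH2Cl2, −78 to −40 °C
Reagents that add atoms: N-bromosuccinimide, O=C1CCC(=O)N1Br
Why: Electrophilic aromatic bromination at a6, which is para to the free a3 hydroxyl and ortho to the a5 silyloxy group, the strongest directing combination in the molecule, so that the free phenol ring reacts before the methyl ether rings.

Step 14
Reactants: 26 bromophenol
Product: 28 ring E trans-dihydrobenzofuran (a3–O–Ce closed; Ce S, Cf S, Ca S; a5 OTIPS, a6 Br), via benzylic alcohol 27 (not isolated)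
Conditions: p-TsOH·H2O (0.3 equiv), MeOH/CH2Cl2 1:4, 0 °C to rt
Reagents that add atoms: none
Why: Acid-mediated SN1 cycloetherification, in which loss of the silyl group and ionisation give the 4-methoxybenzylic cation at Ce, which the neighbouring a3 phenol captures in a 5-exo closure that is reversible, so the more stable trans-2-aryl-3-substituted dihydrobenzofuran should form whatever the configuration of Ce in 26.

Step 15
Reactants: 28 aryl silyl ether; 29 4-methoxybenzyl chloride
Product: 31 a5 4-methoxybenzyl ether of the ring E compound (a6 Br), via caesium phenoxide 30 (not isolated)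
Conditions: CsF (3 equiv), 29 (1.5 equiv), DMF, rt to 50 °C
Reagents that add atoms: none
Why: Fluoride cleaves the aryl silyl ether and the caesium phenoxide is O-alkylated in the same pot (Williamson etherification), the aryl bromide, ring E and all stereocenters being inert.

Step 16
Reactants: 31 aryl bromide; 32 3,5-dimethoxybenzonitrile
Product: 35 hydrazone of the a6 (3,5-dimethoxyphenyl) ketone, via aryllithium 33 (not isolated), via ketimine 34 (not isolated)
Conditions: n-BuLi (1.05 equiv), THF, −78 °C, 5 min; 32 (1.5 equiv), −78 to 0 °C; MeOH; then N2H4·H2O (10 equiv), AcOH (2 equiv), EtOH, 70 °C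
Reagents that add atoms: hydrazine hydrate, NN.O
Why: Bromine–lithium exchange, addition of the aryllithium to the nitrile to give a ketimine that cannot add a second time, then acid-catalysed transimination by hydrazine, which is easier than condensing hydrazine with the doubly ortho-substituted ketone.

Step 17
Reactants: 35 hydrazone
Product: 37 cis ring F heptamethyl ether (C7' R, C8' S), via diaryldiazomethane 36 (not isolated)
Conditions: MnO2 (8 equiv), CH2Cl2, 0 °C, filter; Rh2(PTAD)4 (1 mol%, antipode giving 37 with C7' R), CH2Cl2, 0 °C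
Reagents that add atoms: none
Why: Oxidation of the hydrazone to the diaryldiazomethane followed by rhodium carbene C–H insertion (donor/donor carbene) into the activated benzylic O–CH2 bond in a 1,5 sense, the chiral carboxylate catalyst selecting the carbene face and so setting C7' (R) while the concerted insertion gives the cis-2,3-diaryl ring (C8' S).

Step 18
Reactants: 37 cis ring F compound
Product: 38 heptamethyl ether of the target (ring F trans; C7' R, C8' R)
Conditions: CF3CO2H (5 equiv), CH2Cl2, 0 °C to rt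
Reagents that add atoms: none
Why: Acid-promoted epimerisation by reversible heterolysis of the benzylic C8'–O bond (cation stabilised by the 4-methoxyphenyl group) and re-closure to the thermodynamically preferred trans ring F, C7' having no leaving group and the already trans ring E keeping its configuration.

Step 19
Reactants: 38 heptamethyl ether
Product: 39 CNP0136963.1
Conditions: BBr3 (20 equiv), CH2Cl2, −78 °C to rt; MeOH, then H2O
Reagents that add atoms: none
Why: Lewis acid cleavage of the seven aryl methyl ethers (boron coordination, then SN2 attack of bromide on methyl), the two dihydrobenzofuran C–O bonds, if they open, re-closing to the same trans isomers.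

Compound list
1 | 2-bromo-3,5-dimethoxybenzaldehyde | COc1cc(OC)c(Br)c(C=O)c1 | starting material
2 | bis(pinacolato)borylmethane | CC1(C)OB(CB2OC(C)(C)C(C)(C)O2)OC1(C)C | starting material
3 | (E)-2-[2-(2-bromo-3,5-dimethoxyphenyl)ethenyl]-4,4,5,5-tetramethyl-1,3,2-dioxaborolane | COc1cc(OC)c(Br)c(/C=C/B2OC(C)(C)C(C)(C)O2)c1 | intermediate
4 | (E)-2-[3-(2-bromo-3,5-dimethoxyphenyl)prop-2-en-1-yl]-4,4,5,5-tetramethyl-1,3,2-dioxaborolane | COc1cc(OC)c(Br)c(/C=C/CB2OC(C)(C)C(C)(C)O2)c1 | intermediate
5 | 4-methoxybenzaldehyde | COc1ccc(C=O)cc1 | starting material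
6 | pinacol borate ester of 7 (O–B(pin) on Ce; not isolated) | C=C[C@@H]([C@H](OB1OC(C)(C)C(C)(C)O1)c1ccc(OC)cc1)c1cc(OC)cc(OC)c1Br | intermediate
7 | (1S,2R)-2-(2-bromo-3,5-dimethoxyphenyl)-1-(4-methoxyphenyl)but-3-en-1-ol | C=C[C@@H]([C@H](O)c1ccc(OC)cc1)c1cc(OC)cc(OC)c1Br | intermediate
8 | tert-butyldimethylsilyl ether of 7 | C=C[C@@H]([C@H](O[Si](C)(C)C(C)(C)C)c1ccc(OC)cc1)c1cc(OC)cc(OC)c1Br | intermediate
9 | aryllithium from 8 (Li on d6; not isolated) | C=C[C@@H]([C@H](O[Si](C)(C)C(C)(C)C)c1ccc(OC)cc1)c1cc(OC)cc(OC)c1[Li] | intermediate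
10 | 2-[(1S,2R)-1-(tert-butyldimethylsilyloxy)-1-(4-methoxyphenyl)but-3-en-2-yl]-4,6-dimethoxybenzaldehyde | C=C[C@@H]([C@H](O[Si](C)(C)C(C)(C)C)c1ccc(OC)cc1)c1cc(OC)cc(OC)c1C=O | intermediate
11 | 3,3-dimethoxybutan-2-one | CC(=O)C(C)(OC)OC | starting material
12 | (E)-enone from 10 and 11 | C=C[C@@H]([C@H](O[Si](C)(C)C(C)(C)C)c1ccc(OC)cc1)c1cc(OC)cc(OC)c1/C=C/C(=O)C(C)(OC)OC | intermediate
13 | 4-methoxyphenylboronic acid | COc1ccc(B(O)O)cc1 | starting material
14 | conjugate adduct, Ca (S) ketone with α-ketal | COc1ccc(cc1)[C@H](CC(=O)C(C)(OC)OC)c1c(OC)cc(OC)cc1[C@@H](C=C)[C@H](O[Si](C)(C)C(C)(C)C)c1ccc(OC)cc1 | intermediate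
15 | methylidene ketal (C=CH2 in place of the C=O of 14) | COc1ccc(cc1)[C@H](CC(=C)C(C)(OC)OC)c1c(OC)cc(OC)cc1[C@@H](C=C)[C@H](O[Si](C)(C)C(C)(C)C)c1ccc(OC)cc1 | intermediate
16 | α-methylidene methyl ketone (metathesis substrate) | COc1ccc(cc1)[C@H](CC(=C)C(C)=O)c1c(OC)cc(OC)cc1[C@@H](C=C)[C@H](O[Si](C)(C)C(C)(C)C)c1ccc(OC)cc1 | intermediate
17 | benzo-fused cycloheptenyl methyl ketone (Ca S, Cf R, Ce S) | COc1ccc([C@@H]2CC(C(C)=O)=C[C@@H]([C@H](O[Si](C)(C)C(C)(C)C)c3ccc(OC)cc3)c3cc(OC)cc(OC)c32)cc1 | intermediate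
18 | trifluoroacetyl derivative of 17 (1,3-diketone; not isolated) | COc1ccc([C@@H]2CC(C(=O)CC(=O)C(F)(F)F)=C[C@@H]([C@H](O[Si](C)(C)C(C)(C)C)c3ccc(OC)cc3)c3cc(OC)cc(OC)c32)cc1 | intermediate
19 | benzo-fused cycloheptenyl diazomethyl ketone (Ca S, Cf R, Ce S) | COc1ccc([C@@H]2CC(C(=O)C=[N+]=[N-])=C[C@@H]([C@H](O[Si](C)(C)C(C)(C)C)c3ccc(OC)cc3)c3cc(OC)cc(OC)c32)cc1 | intermediate
20 | triisopropylsilyloxyacetylene | C#CO[Si](C(C)C)(C(C)C)C(C)C | starting material
21 | vinylketene (ketenyl group on a1; not isolated) | COc1ccc([C@@H]2CC(C=C=O)=C[C@@H]([C@H](O[Si](C)(C)C(C)(C)C)c3ccc(OC)cc3)c3cc(OC)cc(OC)c32)cc1 | intermediate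
22 | 4-(cycloheptenyl)-3-(triisopropylsilyloxy)cyclobut-2-en-1-one (both C4 epimers; not isolated) | COc1ccc([C@@H]2CC(C4C(=O)C=C4O[Si](C(C)C)(C(C)C)C(C)C)=C[C@@H]([C@H](O[Si](C)(C)C(C)(C)C)c3ccc(OC)cc3)c3cc(OC)cc(OC)c32)cc1 | intermediate
23 | dienylketene (not isolated) | COc1ccc([C@@H]2CC(C=C(O[Si](C(C)C)(C(C)C)C(C)C)C=C=O)=C[C@@H]([C@H](O[Si](C)(C)C(C)(C)C)c3ccc(OC)cc3)c3cc(OC)cc(OC)c32)cc1 | intermediate
24 | cyclohexa-2,4-dienone tautomer of 25 (a2 sp3; not isolated) | COc1ccc([C@@H]2CC4=CC(O[Si](C(C)C)(C(C)C)C(C)C)=CC(=O)C4[C@@H]([C@H](O[Si](C)(C)C(C)(C)C)c3ccc(OC)cc3)c3cc(OC)cc(OC)c32)cc1 | intermediate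
25 | ring B phenol: a3 OH, a5 OTIPS, a4 and a6 H (Ca S, Cf S, Ce S) | COc1ccc([C@@H]2Cc3c(c(O)cc(O[Si](C(C)C)(C(C)C)C(C)C)c3)[C@@H]([C@H](O[Si](C)(C)C(C)(C)C)c3ccc(OC)cc3)c3cc(OC)cc(OC)c32)cc1 | intermediate
26 | a6-bromo derivative of 25 | COc1ccc([C@@H]2Cc3c(c(O)cc(O[Si](C(C)C)(C(C)C)C(C)C)c3Br)[C@@H]([C@H](O[Si](C)(C)C(C)(C)C)c3ccc(OC)cc3)c3cc(OC)cc(OC)c32)cc1 | intermediate
27 | Ce carbinol from 26 (not isolated) | COc1ccc([C@@H]2Cc3c(c(O)cc(O[Si](C(C)C)(C(C)C)C(C)C)c3Br)[C@@H]([C@H](O)c3ccc(OC)cc3)c3cc(OC)cc(OC)c32)cc1 | intermediate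
28 | ring E trans-dihydrobenzofuran, a5 OTIPS, a6 Br (Ca S, Cf S, Ce S) | COc1ccc([C@@H]2Cc3c4c(cc(O[Si](C(C)C)(C(C)C)C(C)C)c3Br)O[C@H](c3ccc(OC)cc3)[C@H]4c3cc(OC)cc(OC)c32)cc1 | intermediate
29 | 4-methoxybenzyl chloride | COc1ccc(CCl)cc1 | starting material
30 | caesium a5 phenoxide from 28 (not isolated) | COc1ccc([C@@H]2Cc3c4c(cc([O-])c3Br)O[C@H](c3ccc(OC)cc3)[C@H]4c3cc(OC)cc(OC)c32)cc1.[Cs+] | intermediate
31 | a5 4-methoxybenzyl ether, a6 Br | COc1ccc([C@@H]2Cc3c4c(cc(OCc5ccc(OC)cc5)c3Br)O[C@H](c3ccc(OC)cc3)[C@H]4c3cc(OC)cc(OC)c32)cc1 | intermediate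
32 | 3,5-dimethoxybenzonitrile | COc1cc(OC)cc(C#N)c1 | starting material
33 | aryllithium from 31 (Li on a6; not isolated) | COc1ccc([C@@H]2Cc3c4c(cc(OCc5ccc(OC)cc5)c3[Li])O[C@H](c3ccc(OC)cc3)[C@H]4c3cc(OC)cc(OC)c32)cc1 | intermediate
34 | N–H ketimine on a6 (not isolated) | COc1ccc([C@@H]2Cc3c4c(cc(OCc5ccc(OC)cc5)c3C(=N)c3cc(OC)cc(OC)c3)O[C@H](c3ccc(OC)cc3)[C@H]4c3cc(OC)cc(OC)c32)cc1 | intermediate
35 | hydrazone of the a6 diaryl ketone (C=N isomers) | COc1ccc([C@@H]2Cc3c4c(cc(OCc5ccc(OC)cc5)c3C(=NN)c3cc(OC)cc(OC)c3)O[C@H](c3ccc(OC)cc3)[C@H]4c3cc(OC)cc(OC)c32)cc1 | intermediate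
36 | diaryldiazomethane on a6 (not isolated) | COc1ccc([C@@H]2Cc3c4c(cc(OCc5ccc(OC)cc5)c3C(=[N+]=[N-])c3cc(OC)cc(OC)c3)O[C@H](c3ccc(OC)cc3)[C@H]4c3cc(OC)cc(OC)c32)cc1 | intermediate
37 | heptamethyl ether with cis ring F (C7' R, C8' S) | COc1ccc([C@@H]2Cc3c4c(cc5c3[C@@H](c3cc(OC)cc(OC)c3)[C@@H](c3ccc(OC)cc3)O5)O[C@H](c3ccc(OC)cc3)[C@H]4c3cc(OC)cc(OC)c32)cc1 | intermediate
38 | heptamethyl ether of the target (rings E and F trans; Ca S, Cf S, Ce S, C7' R, C8' R) | COc1ccc([C@@H]2Cc3c4c(cc5c3[C@@H](c3cc(OC)cc(OC)c3)[C@H](c3ccc(OC)cc3)O5)O[C@H](c3ccc(OC)cc3)[C@H]4c3cc(OC)cc(OC)c32)cc1 | intermediate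
39 | CNP0136963.1 | Oc1ccc([C@@H]2Cc3c4c(cc5c3[C@@H](c3cc(O)cc(O)c3)[C@H](c3ccc(O)cc3)O5)O[C@H](c3ccc(O)cc3)[C@H]4c3cc(O)cc(O)c32)cc1 | target

Total step count: 19. Longest linear sequence: 19 steps (from 1; all other building blocks are purchased).

Steps most likely to fail

Step 12. What may go wrong: the photolysis is incomplete or diverted, because four alkoxyarene chromophores compete for the light and the carbene or ketene can be lost before the alkyne captures it. Fallback: setting out from 19, the Wolff rearrangement is run without light using AgO2CPh and Et3N in aqueous THF, which should give the homologous β,γ-unsaturated acid F1. 1-Chloro-N,N,2-trimethylprop-1-en-1-amine in CH2Cl2 converts it under neutral conditions into the acid chloride F2. Slow addition of Et3N to F2 and 20 in toluene at 80 °C generates the same vinylketene 21 by dehydrochlorination, and the sequence runs on through 22, 23 and 24 to rejoin the route at 25.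

Step 17. What may go wrong: loss of catalyst control over the carbene face, since the carbene carbon is flanked by the ether arm and by the ring C methylene, or dimerisation of the diazo compound to the azine. Fallback: setting out from 28, bromine–lithium exchange (n-BuLi, THF, −78 °C) gives the aryllithium F3, which adds to 3,5-dimethoxybenzaldehyde to give the benzhydrol F4 (carbinol epimers, of no consequence). Bu4NF removes the silyl group to give the ortho-hydroxybenzhydrol F5, and sodium 4-toluenesulfinate with HCO2H exchanges the benzhydrylic hydroxyl for a sulfonyl group to give the sulfone F6. Cs2CO3 in CH2Cl2 eliminates sulfinate to the ortho-quinone methide F7, which is intercepted by the ylide formed from an S-(4-methoxybenzyl)sulfonium salt of non-racemic isothiocineole. Conjugate addition at C7' and displacement of the sulfide by the phenoxide, a (4+1) annulation, should close the trans ring F directly and rejoin the route at 38. The chiral sulfide provides reagent control, and the minor trans isomer, a diastereomer that differs only in ring F, would be removed by chromatography.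

Step 7. What may go wrong: slow carbometalation at the β-carbon, whose aryl group is substituted at both ortho positions, so that protodeboronation of 13 takes over, or erosion of facial control by the resident stereocenters. Fallback: setting out from 10, olefination with diethyl {2-oxo-2-[(4R)-2-oxo-4-phenyl-1,3-oxazolidin-3-yl]ethyl}phosphonate (LiCl, iPr2NEt, MeCN) gives the (E)-N-enoyl oxazolidinone F8. 4-Methoxyphenylmagnesium bromide and CuBr·SMe2 in THF/Me2S at −40 °C add to the chelated syn-s-cis imide on the face away from the 4-phenyl group and should give the adduct F9 with Ca (S). Me(MeO)NH·HCl and AlMe3 release the auxiliary and give the Weinreb amide F10; 1-ethoxyvinyllithium gives the α-ethoxy enone F11; Ph3P=CH2 gives the 2-ethoxy diene F12. Dilute aqueous oxalic acid hydrolyses the enol ether and rejoins the route at 16.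

Further compounds
F1 | step 12 | β,γ-unsaturated acid (a1–CH2–CO2H) from 19 | COc1ccc([C@@H]2CC(CC(=O)O)=C[C@@H]([C@H](O[Si](C)(C)C(C)(C)C)c3ccc(OC)cc3)c3cc(OC)cc(OC)c32)cc1
F2 | step 12 | acid chloride of F1 | COc1ccc([C@@H]2CC(CC(=O)Cl)=C[C@@H]([C@H](O[Si](C)(C)C(C)(C)C)c3ccc(OC)cc3)c3cc(OC)cc(OC)c32)cc1
F3 | step 17 | aryllithium from 28 (Li on a6) | COc1ccc([C@@H]2Cc3c4c(cc(O[Si](C(C)C)(C(C)C)C(C)C)c3[Li])O[C@H](c3ccc(OC)cc3)[C@H]4c3cc(OC)cc(OC)c32)cc1
F4 | step 17 | a6 (3,5-dimethoxyphenyl)hydroxymethyl compound, a5 OTIPS (carbinol epimers) | COc1ccc([C@@H]2Cc3c4c(cc(O[Si](C(C)C)(C(C)C)C(C)C)c3C(O)c3cc(OC)cc(OC)c3)O[C@H](c3ccc(OC)cc3)[C@H]4c3cc(OC)cc(OC)c32)cc1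
F5 | step 17 | ortho-hydroxybenzhydrol (a5 OH) | COc1ccc([C@@H]2Cc3c4c(cc(O)c3C(O)c3cc(OC)cc(OC)c3)O[C@H](c3ccc(OC)cc3)[C@H]4c3cc(OC)cc(OC)c32)cc1
F6 | step 17 | 4-tolylsulfonyl derivative of F5 (sulfone on the benzhydrylic carbon) | COc1ccc([C@@H]2Cc3c4c(cc(O)c3C(c3cc(OC)cc(OC)c3)S(=O)(=O)c3ccc(C)cc3)O[C@H](c3ccc(OC)cc3)[C@H]4c3cc(OC)cc(OC)c32)cc1
F7 | step 17 | ortho-quinone methide (a5 C=O, a6=C7') | COc1ccc([C@@H]2CC3=C4C(=CC(=O)C3=Cc3cc(OC)cc(OC)c3)O[C@H](c3ccc(OC)cc3)[C@H]4c3cc(OC)cc(OC)c32)cc1
F8 | step 7 | (E)-N-enoyl (4R)-4-phenyloxazolidinone from 10 | C=C[C@@H]([C@H](O[Si](C)(C)C(C)(C)C)c1ccc(OC)cc1)c1cc(OC)cc(OC)c1/C=C/C(=O)N1C(=O)OC[C@H]1c1ccccc1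
F9 | step 7 | conjugate adduct imide, Ca (S) | COc1ccc(cc1)[C@H](CC(=O)N1C(=O)OC[C@H]1c1ccccc1)c1c(OC)cc(OC)cc1[C@@H](C=C)[C@H](O[Si](C)(C)C(C)(C)C)c1ccc(OC)cc1
F10 | step 7 | Weinreb amide | COc1ccc(cc1)[C@H](CC(=O)N(C)OC)c1c(OC)cc(OC)cc1[C@@H](C=C)[C@H](O[Si](C)(C)C(C)(C)C)c1ccc(OC)cc1
F11 | step 7 | α-ethoxy enone | COc1ccc(cc1)[C@H](CC(=O)C(=C)OCC)c1c(OC)cc(OC)cc1[C@@H](C=C)[C@H](O[Si](C)(C)C(C)(C)C)c1ccc(OC)cc1
F12 | step 7 | 2-ethoxy-3-methylidene diene | COc1ccc(cc1)[C@H](CC(=C)C(=C)OCC)c1c(OC)cc(OC)cc1[C@@H](C=C)[C@H](O[Si](C)(C)C(C)(C)C)c1ccc(OC)cc1
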